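The numbers in the tables stem from a simulated flask on assumed constants; scatter was added.

The autumn, dusk and midnight runs stand behind this flask.

| flask | left-handed substrate | right-handed substrate | partner | protic impurity | precatalyst | remark | time |
|---|---|---|---|---|---|---|---|
| autumn | 2 mM | 2 mM | 6 mM | 0.10 mM | 67 µM | run made earlier |  |
| dusk | 2 mM | 2 mM | 6 mM | 0.10 mM | 150 µM | run made earlier |  |
| midnight | 2 mM | 2 mM | 6 mM | 0.15 mM | 100 µM | run made earlier |  |
| flask | 2.0 mM | 2.0 mM | 6.00 mM | 0.100 mM | 100 µM |  | 5.0 min |

- autumn (time / min: left-handed substrate / %, right-handed substrate / %): 0.200: 50, 48; 0.667: 45, 39; 1.00: 39, 27; 1.50: 33, 21; 2.50: 23, 5; 3.00: 21, 9; 4.00: 17, 4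
- dusk (time / min: left-handed substrate / %, right-handed substrate / %): 0.200: 47, 42; 0.667: 38, 18; 1.00: 29, 13; 1.50: 19, 2; 2.50: 5, 3; 3.00: 4, 0; 4.00: 1, 1
- midnight (time / min: left-handed substrate / %, right-handed substrate / %): 0.833: 38, 29; 1.50: 25, 11; 2.50: 18, 4; 3.00: 9, 0; 4.00: 4, 0

(scatter of a reading: 2 percentage points)

- free catalyst is single-handed; left-handed substrate and right-handed substrate are mirror images of each other, charged as a racemate, each of them at the stated concentration
- an excess is below zero if the other one leads

1. part of the left-handed substrate and right-handed substrate charged together that has reacted at 5.0 min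
2. excess of left-handed product over right-handed product in the product at 5.0 min
3. excess of right-handed substrate over left-handed substrate among what is left of the two at 5.0 min

At one moment, how much faster does a right-handed molecule react than a left-handed one? I take the logarithm of the fraction of right-handed charge left and divide it by the same logarithm for the left-handed charge. This is the selectivity factor. Pooled over autumn at 1.50 min, dusk at 1.00 min and midnight at 1.50 min, it reads 2.26.

Does it drift? Run by run I read 2.09, 2.47 and 2.18, with precatalyst going from 67 µM to 150 µM. Midnight reads 2.47 at 2.50 min, but that rests on a reading of 4% with a scatter of 2 percentage points. I see no drift beyond the scatter.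

So, while the factor holds, the right-handed fraction left equals the left-handed fraction left raised to that power.

The forecast gives c 97%, eP −2.7% and eS −80%, on the ground: “Right-handed substrate is consumed about twice as fast as left-handed”.

How far does the left-handed substrate go? I take over the forecast's conversion. Counting the remainder as left-handed, the flask keeps 6.00% of its left-handed charge. Raised to the factor, that leaves 0.176% of the right-handed charge, so nearly all of the remainder is left-handed and my eS is −94.3%, which differs from the forecast's.

The flask gives c 97.2%, eP 0.273% and eS −94.8%, which is 15 points below the forecast.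

free catalyst + left-handed substrate ⇌ catalyst intermediate A (K = 280 M⁻¹, k = 21000 M⁻¹ s⁻¹); left-handed product ⇌ right-handed product (k = 0.0590 s⁻¹); precatalyst → free catalyst (k = 0.0730 s⁻¹); partner + catalyst intermediate B → free catalyst + right-handed product (k = 76.0 M⁻¹ s⁻¹); partner + protic impurity → quenched reagent (k = 270 M⁻¹ s⁻¹); free catalyst + right-handed substrate ⇌ catalyst intermediate B (K = 1900 M⁻¹, k = 32000 M⁻¹ s⁻¹); partner + catalyst intermediate A → free catalyst + left-handed product (k = 210 M⁻¹ s⁻¹) At 5.00 min the flask holds 5.4% of its left-handed charge and 0.14% of its right-handed charge, and that left-handed rest raised to 2.26 is 0.137%. The neighbour charged with 1.5 mM of partner reaches c 32.5% and holds 79% of its left-handed charge. Raised to 2.26, that is 58.7%, and the neighbour holds 56% of its right-handed charge.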